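The route rests on the cyclohexane ring of the 6-oxabicyclo[3.2.1]octane: its two oxygen-bearing carbons, C2 (CHOH) and C5 (the C(CH3)–O bridgehead), are cis-1,4 and flank the C3–C4 ethano unit. The key step therefore stitches ethene, as a titanacyclopropane 1,2-dicarbanion, between an aldehyde and a methyl ketone, forming C2–C3 and C4–C5 in one operation with both oxygens on one titanium. Its precursor is an acyclic 1,4-keto aldehyde whose quaternary C1 and tertiary C8 stereocentres come from (S)-5-methylfuran-2(5H)-one by conjugate addition and two enolate alkylations. Williamson closure of the O6–C7 bond and a Mitsunobu reaction with umbelliferone finish the route.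

Key step: step 8

Remark on locants: C1–C8 and O6 are those of the 6-oxabicyclo[3.2.1]octane core (C1 methyl-bearing quaternary bridgehead, C2 carbinol carbon, C3 and C4 the ethano carbons, C5 oxygenated bridgehead, O6, C7 methylene, C8 side-chain carbon). Lactone locants are called "lactone C3/C4/C5".

Assumption: (S)-5-methylfuran-2(5H)-one is taken as a purchased chiral-pool compound (otherwise three routine steps from ethyl (S)-lactate), and 4-methoxybenzyl chloromethyl ether as a purchased reagent.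

Step 1
Reactants: 1 4-bromobut-1-yne
Product: 3 ethyl (2E)-5-bromo-3-methylpent-2-enoate, via alkenylalane 2 (not isolated)
Conditions: Me3Al, Cp2ZrCl2 (20 mol %), CH2Cl2, 0 °C to rt; then ClCO2Et, 0 °C to rt
Reagents that add atoms: trimethylaluminium C[Al](C)C; ethyl chloroformate CCOC(=O)Cl
Why: Zirconium-catalysed Negishi carboalumination adds methyl and aluminium syn across the terminal alkyne (methyl to the internal carbon), and acylation of the alkenylalane with retention should fix the E trisubstituted alkene while the primary bromide stays inert.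

Step 2
Reactants: 3 ethyl (2E)-5-bromo-3-methylpent-2-enoate
Product: 4 (2E)-5-bromo-3-methylpent-2-en-1-ol
Conditions: iBu2AlH (DIBAL-H), CH2Cl2, −78 to 0 °C
Reagents that add atoms: none
Why: DIBAL-H reduces the conjugated ester to the allylic alcohol by 1,2-hydride delivery without touching the primary bromide or the alkene geometry (ester reduction).

Step 3
Reactants: 4 (2E)-5-bromo-3-methylpent-2-en-1-ol
Product: 5 {[(2E)-5-bromo-3-methylpent-2-en-1-yl]oxy}(tert-butyl)diphenylsilane
Conditions: TBDPSCl, imidazole, CH2Cl2, 0 °C to rt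
Reagents that add atoms: tert-butyl(chloro)diphenylsilane CC(C)(C)[Si](Cl)(c1ccccc1)c1ccccc1
Why: Silylation of the primary allylic alcohol gives a TBDPS ether that should survive the organometallic, hydride, oxidative and basic steps that follow.

Step 4
Reactants: 5 {[(2E)-5-bromo-3-methylpent-2-en-1-yl]oxy}(tert-butyl)diphenylsilane; 6 (S)-5-methylfuran-2(5H)-one
Product: 9 (3S,4R,5S)-4-{(3E)-5-[(tert-butyldiphenylsilyl)oxy]-3-methylpent-3-en-1-yl}-3-{[(4-methoxybenzyl)oxy]methyl}-5-methyloxolan-2-one, via Grignard reagent 7 (not isolated), via magnesium enolate 8 (not isolated)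
Conditions: Mg, THF, rt; CuBr·SMe2 (15 mol %), then 6, THF, −78 °C; then PMBOCH2Cl, DMPU, −78 to −20 °C
Reagents that add atoms: 4-methoxybenzyl chloromethyl ether COc1ccc(COCCl)cc1
Why: Copper-catalysed conjugate addition of the Grignard reagent should occur anti to the lactone C5 methyl group, and the magnesium enolate is then alkylated anti to the new lactone C4 substituent (tandem conjugate addition–enolate alkylation), which sets the 4,5-trans and 3,4-trans relationships.

Step 5
Reactants: 9 the 3,4-trans-4,5-trans lactone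
Product: 11 (3R,4R,5S)-4-{(3E)-5-[(tert-butyldiphenylsilyl)oxy]-3-methylpent-3-en-1-yl}-3-{[(4-methoxybenzyl)oxy]methyl}-3,5-dimethyloxolan-2-one, via lithium enolate 10 (not isolated)
Conditions: LiN(iPr)2 (LDA), THF, −78 °C; then MeI, DMPU, −78 to −60 °C
Reagents that add atoms: iodomethane CI
Why: The enolate is planar at lactone C3 and methyl iodide should again approach anti to the adjacent lactone C4 side chain, so the CH2OPMB group ends cis to the side chain and the quaternary centre (future C1) is set, while the low temperature suppresses β-elimination of the alkoxide (enolate alkylation).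

Step 6
Reactants: 11 the quaternary lactone
Product: 12 (2S,3R,4S)-3-{(3E)-5-[(tert-butyldiphenylsilyl)oxy]-3-methylpent-3-en-1-yl}-2-{[(4-methoxybenzyl)oxy]methyl}-2-methylpentane-1,4-diol
Conditions: LiAlH4, THF, 0 °C
Reagents that add atoms: none
Why: LiAlH4 reduces the lactone to the 1,4-diol without affecting the silyl ether, the PMB ether or the alkene (lactone reduction).

Step 7
Reactants: 12 the 1,4-diol
Product: 13 (2R,3R)-3-{(3E)-5-[(tert-butyldiphenylsilyl)oxy]-3-methylpent-3-en-1-yl}-2-{[(4-methoxybenzyl)oxy]methyl}-2-methyl-4-oxopentanal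
Conditions: (COCl)2, DMSO, CH2Cl2, −78 °C; then Et3N, −78 to 0 °C
Reagents that add atoms: none
Why: Swern oxidation activates both hydroxyls before the base is added, so the primary and the secondary alcohol are oxidised together and the lactol-to-lactone path typical of 1,4-diols is avoided, and the α-stereocentre next to a quaternary carbon should not epimerise at low temperature.

Step 8
Reactants: 13 the 1,4-keto aldehyde
Product: 16 (1S,2R,3R,4R)-2-{(3E)-5-[(tert-butyldiphenylsilyl)oxy]-3-methylpent-3-en-1-yl}-3-{[(4-methoxybenzyl)oxy]methyl}-1,3-dimethylcyclohexane-1,4-diol, via oxatitanacyclopentane 14 (not isolated), via titanium diolate 15 (not isolated)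
Conditions: Ti(OiPr)4, EtMgBr (2 equiv per Ti), Et2O, −78 to −50 °C; then 13, −50 to 0 °C; aq. potassium sodium tartrate
Reagents that add atoms: ethylmagnesium bromide CC[Mg]Br
Why: Proposed new method: Ti(OiPr)4 and two equivalents of EtMgBr give Et2Ti(OiPr)2, which loses ethane by β-hydride abstraction to the titanacyclopropane (iPrO)2Ti(η2-C2H4), a 1,2-dicarbanion on divalent titanium; this should insert the aldehyde of 13 into one Ti–C bond (oxatitanacyclopentane 14, new bond C2–C3), after which the remaining alkyl–titanium bond adds to the methyl ketone (new bond C4–C5) to give the diolate 15, hydrolysed to 16. The closest known reaction types are the Kulinkovich cyclopropanol synthesis (the same titanacyclopropane undergoing two successive carbonyl insertions at one ester carbon), the double carbonyl addition of zirconocene–diene complexes to give 1,6-diols and the annulation of niobium–alkyne complexes with aryl 1,2-dialdehydes, but an ethene complex bridging the two different carbonyl groups of a 1,4-keto aldehyde into a cyclohexane-1,4-diol has not been shown. The carbocycle is closed in the second insertion, a 6-exo-trig attack of the titanium-bound C4 carbon on the ketone carbonyl inside a seven-membered dioxatitanacycle. Both new stereocentres are set by the metal: the two oxygens must stay on the same titanium, which forces the C2–O and C5–O bonds cis-1,4 across a boat-like ring, and of the two such boats the one that keeps the C8 side chain and the C1 CH2OPMB group pseudo-equatorial (with only H and CH3 eclipsed underneath) should be preferred, so both oxygens end cis to the CH2OPMB group as the later ether closure requires. The step needs ethene transfer to win over ethyl addition, pinacol-type coupling and aldol closure of the keto aldehyde, which is secured by forming the titanacyclopropane completely at low temperature before 13 is added and by the inertness of the trisubstituted alkene, the silyl ether and the PMB ether towards the reagent.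

Step 9
Reactants: 16 the PMB-protected cyclohexane-1,4-diol
Product: 17 (1S,2R,3R,4R)-2-{(3E)-5-[(tert-butyldiphenylsilyl)oxy]-3-methylpent-3-en-1-yl}-3-(hydroxymethyl)-1,3-dimethylcyclohexane-1,4-diol
Conditions: DDQ, CH2Cl2/H2O, 0 °C to rt
Reagents that add atoms: none
Why: DDQ oxidises the electron-rich PMB ether to an oxocarbenium ion that water hydrolyses, which should leave the TBDPS ether, the trisubstituted alkene and the free alcohols untouched (oxidative PMB cleavage).

Step 10
Reactants: 17 the triol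
Product: 19 (1R,2R,5S,8R)-8-{(3E)-5-[(tert-butyldiphenylsilyl)oxy]-3-methylpent-3-en-1-yl}-1,5-dimethyl-6-oxabicyclo[3.2.1]octan-2-ol, via tosylate 18 (not isolated)
Conditions: TsCl, Et3N, DMAP (cat.), CH2Cl2, 0 °C; then KOtBu, THF, 0 °C to rt
Reagents that add atoms: none
Why: The primary hydroxyl should be sulfonylated in preference to the hindered secondary and the tertiary hydroxyl, and the tertiary C5 alkoxide, cis and 1,3-diaxial to the CH2OTs group, then closes the O6–C7 bond by 5-exo-tet displacement (intramolecular Williamson etherification) without touching any stereocentre.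

Step 11
Reactants: 19 the silyl-protected bicyclic ether
Product: 20 (1R,2R,5S,8R)-8-[(3E)-5-hydroxy-3-methylpent-3-en-1-yl]-1,5-dimethyl-6-oxabicyclo[3.2.1]octan-2-ol
Conditions: Bu4NF, THF, rt
Reagents that add atoms: none
Why: Fluoride cleaves the Si–O bond of the TBDPS ether and nothing else in the molecule should respond to it (desilylation).

Step 12
Reactants: 20 the allylic alcohol; 21 umbelliferone (7-hydroxy-2H-chromen-2-one)
Product: 22 7-{[(2E)-5-[(1R,2R,5S,8R)-2-hydroxy-1,5-dimethyl-6-oxabicyclo[3.2.1]octan-8-yl]-3-methylpent-2-en-1-yl]oxy}-2H-chromen-2-one (CNP0178104.1)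
Conditions: PPh3, DIAD, THF, 0 °C to rt
Reagents that add atoms: none
Why: In the Mitsunobu etherification the acidic phenol of umbelliferone should displace the activated primary allylic alcohol, while the hindered secondary C2 hydroxyl next to the quaternary C1 stays untouched and the alkene geometry is retained.

Compound list
1 | 4-bromobut-1-yne | BrCCC#C | starting material
2 | (E)-(4-bromo-2-methylbut-1-en-1-yl)dimethylalane | C/C(=C\[Al](C)C)CCBr | intermediate
3 | ethyl (2E)-5-bromo-3-methylpent-2-enoate | C/C(=C\C(=O)OCC)CCBr | intermediate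
4 | (2E)-5-bromo-3-methylpent-2-en-1-ol | C/C(=C\CO)CCBr | intermediate
5 | {[(2E)-5-bromo-3-methylpent-2-en-1-yl]oxy}(tert-butyl)diphenylsilane | C/C(=C\CO[Si](c1ccccc1)(c1ccccc1)C(C)(C)C)CCBr | intermediate
6 | (S)-5-methylfuran-2(5H)-one | C[C@@H]1OC(=O)C=C1 | starting material
7 | bromo{(3E)-5-[(tert-butyldiphenylsilyl)oxy]-3-methylpent-3-en-1-yl}magnesium | C/C(=C\CO[Si](c1ccccc1)(c1ccccc1)C(C)(C)C)CC[Mg]Br | intermediate
8 | bromomagnesium enolate of the (4R,5S)-4-alkyl-5-methyl lactone (4,5-trans) | C/C(=C\CO[Si](c1ccccc1)(c1ccccc1)C(C)(C)C)CC[C@H]1[C@H](C)OC(O[Mg]Br)=C1 | intermediate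
9 | (3S,4R,5S)-4-{(3E)-5-[(tert-butyldiphenylsilyl)oxy]-3-methylpent-3-en-1-yl}-3-{[(4-methoxybenzyl)oxy]methyl}-5-methyloxolan-2-one | C/C(=C\CO[Si](c1ccccc1)(c1ccccc1)C(C)(C)C)CC[C@H]1[C@H](C)OC(=O)[C@@H]1COCc1ccc(OC)cc1 | intermediate
10 | lithium enolate of 9 (lactone C4 R, lactone C5 S) | C/C(=C\CO[Si](c1ccccc1)(c1ccccc1)C(C)(C)C)CC[C@H]1[C@H](C)OC(O[Li])=C1COCc1ccc(OC)cc1 | intermediate
11 | (3R,4R,5S)-4-{(3E)-5-[(tert-butyldiphenylsilyl)oxy]-3-methylpent-3-en-1-yl}-3-{[(4-methoxybenzyl)oxy]methyl}-3,5-dimethyloxolan-2-one | C/C(=C\CO[Si](c1ccccc1)(c1ccccc1)C(C)(C)C)CC[C@H]1[C@H](C)OC(=O)[C@@]1(C)COCc1ccc(OC)cc1 | intermediate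
12 | (2S,3R,4S)-3-{(3E)-5-[(tert-butyldiphenylsilyl)oxy]-3-methylpent-3-en-1-yl}-2-{[(4-methoxybenzyl)oxy]methyl}-2-methylpentane-1,4-diol | C/C(=C\CO[Si](c1ccccc1)(c1ccccc1)C(C)(C)C)CC[C@@H]([C@H](C)O)[C@@](C)(CO)COCc1ccc(OC)cc1 | intermediate
13 | (2R,3R)-3-{(3E)-5-[(tert-butyldiphenylsilyl)oxy]-3-methylpent-3-en-1-yl}-2-{[(4-methoxybenzyl)oxy]methyl}-2-methyl-4-oxopentanal | C/C(=C\CO[Si](c1ccccc1)(c1ccccc1)C(C)(C)C)CC[C@@H](C(C)=O)[C@@](C)(C=O)COCc1ccc(OC)cc1 | intermediate
14 | 2,2-diisopropoxy-1-oxa-2-titanacyclopentane from aldehyde insertion (ring Ti–O–CH–CH2–CH2; carbinol carbon configured as C4 of 16; ketone still free) | C/C(=C\CO[Si](c1ccccc1)(c1ccccc1)C(C)(C)C)CC[C@@H](C(C)=O)[C@](C)(COCc1ccc(OC)cc1)[C@H]1CC[Ti](OC(C)C)(OC(C)C)O1 | intermediate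
15 | diisopropoxytitanium diolate of 16 (2,4-dioxa-3-titanabicyclo[3.2.2]nonane core; both oxygens cis on one titanium) | C/C(=C\CO[Si](c1ccccc1)(c1ccccc1)C(C)(C)C)CC[C@H]1[C@@](C)(O[Ti]2(OC(C)C)OC(C)C)CC[C@@H](O2)[C@@]1(C)COCc1ccc(OC)cc1 | intermediate
16 | (1S,2R,3R,4R)-2-{(3E)-5-[(tert-butyldiphenylsilyl)oxy]-3-methylpent-3-en-1-yl}-3-{[(4-methoxybenzyl)oxy]methyl}-1,3-dimethylcyclohexane-1,4-diol | C/C(=C\CO[Si](c1ccccc1)(c1ccccc1)C(C)(C)C)CC[C@H]1[C@@](C)(O)CC[C@@H](O)[C@@]1(C)COCc1ccc(OC)cc1 | intermediate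
17 | (1S,2R,3R,4R)-2-{(3E)-5-[(tert-butyldiphenylsilyl)oxy]-3-methylpent-3-en-1-yl}-3-(hydroxymethyl)-1,3-dimethylcyclohexane-1,4-diol | C/C(=C\CO[Si](c1ccccc1)(c1ccccc1)C(C)(C)C)CC[C@H]1[C@@](C)(O)CC[C@@H](O)[C@@]1(C)CO | intermediate
18 | primary 4-methylbenzenesulfonate of triol 17 (same configuration) | C/C(=C\CO[Si](c1ccccc1)(c1ccccc1)C(C)(C)C)CC[C@H]1[C@@](C)(O)CC[C@@H](O)[C@@]1(C)COS(=O)(=O)c1ccc(C)cc1 | intermediate
19 | (1R,2R,5S,8R)-8-{(3E)-5-[(tert-butyldiphenylsilyl)oxy]-3-methylpent-3-en-1-yl}-1,5-dimethyl-6-oxabicyclo[3.2.1]octan-2-ol | C/C(=C\CO[Si](c1ccccc1)(c1ccccc1)C(C)(C)C)CC[C@@H]1[C@]2(C)CO[C@@]1(C)CC[C@H]2O | intermediate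
20 | (1R,2R,5S,8R)-8-[(3E)-5-hydroxy-3-methylpent-3-en-1-yl]-1,5-dimethyl-6-oxabicyclo[3.2.1]octan-2-ol | C/C(=C\CO)CC[C@@H]1[C@]2(C)CO[C@@]1(C)CC[C@H]2O | intermediate
21 | umbelliferone (7-hydroxy-2H-chromen-2-one) | O=c1ccc2ccc(O)cc2o1 | starting material
22 | 7-{[(2E)-5-[(1R,2R,5S,8R)-2-hydroxy-1,5-dimethyl-6-oxabicyclo[3.2.1]octan-8-yl]-3-methylpent-2-en-1-yl]oxy}-2H-chromen-2-one | C/C(=C\COc1ccc2ccc(=O)oc2c1)CC[C@@H]1[C@]2(C)CO[C@@]1(C)CC[C@H]2O | target

Total step count: 12. Longest linear sequence: 12 steps (1 to 22); compounds 6 and 21 enter as purchased materials.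

Steps most likely to fail

Step 8 (proposed new method). Ethyl transfer or reduction of the aldehyde by residual ethyl–metal species, reductive coupling of carbonyl groups by divalent titanium, or a stalled ketone insertion may compete. Attack on the wrong aldehyde face would give a metal-bridged diolate with both oxygens trans to the CH2OPMB group. The fallback uses known chemistry and sets out from keto aldehyde 13. Double 1,2-addition of vinylmagnesium bromide with CeCl3 (THF, −78 °C) should form the same two bonds in one operation and give (3R,4R,5R,6S)-5-{(3E)-5-[(tert-butyldiphenylsilyl)oxy]-3-methylpent-3-en-1-yl}-4-{[(4-methoxybenzyl)oxy]methyl}-4,6-dimethylocta-1,7-diene-3,6-diol F1, the required diastereomer being separated by chromatography. Ring-closing metathesis with the second-generation Grubbs catalyst (CH2Cl2, 40 °C) should then give (1S,4R,5R,6R)-6-{(3E)-5-[(tert-butyldiphenylsilyl)oxy]-3-methylpent-3-en-1-yl}-5-{[(4-methoxybenzyl)oxy]methyl}-1,5-dimethylcyclohex-2-ene-1,4-diol F2. Diimide (from 2-nitrobenzenesulfonohydrazide and Et3N) should reduce the disubstituted ring alkene in preference to the trisubstituted side-chain alkene, and the route is rejoined at 16.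

Step 5. The enolate may lose 4-methoxybenzyl alkoxide by β-elimination, or facial selectivity may erode because the electrophile enters syn to the lactone C5 methyl group. The fallback sets out from 5 and 6 and quaternises a β-oxido dianion, which cannot eliminate. Copper-catalysed conjugate addition with a proton quench (aqueous NH4Cl) should give (4R,5S)-4-{(3E)-5-[(tert-butyldiphenylsilyl)oxy]-3-methylpent-3-en-1-yl}-5-methyloxolan-2-one F3. Aldol reaction of its lithium enolate with gaseous formaldehyde should give the (3S,4R,5S)-3-(hydroxymethyl) lactone F4. Fráter–Seebach-type dianion methylation (LiN(iPr)2, 2.2 equiv; MeI) should give the (3R,4R,5S)-3-(hydroxymethyl)-3,5-dimethyl lactone F5. Protection with 4-methoxybenzyl 2,2,2-trichloroacetimidate and catalytic TfOH rejoins the route at 11.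

Step 10. Sulfonylation may occur at the secondary hydroxyl, or the secondary C2 alkoxide may compete with the tertiary one by oxetane closure or by Grob-type fragmentation of the 1,3-hydroxy tosylate. The fallback sets out from 16 and removes the competing hydroxyl before ring closure. Dess–Martin oxidation of the secondary alcohol should give (2R,3R,4S)-3-{(3E)-5-[(tert-butyldiphenylsilyl)oxy]-3-methylpent-3-en-1-yl}-4-hydroxy-2-{[(4-methoxybenzyl)oxy]methyl}-2,4-dimethylcyclohexan-1-one F6. DDQ should then give the (2R,3R,4S)-4-hydroxy-2-(hydroxymethyl) ketone F7. TsCl and Et3N should give its primary tosylate F8, which KOtBu should close to (1R,5S,8R)-8-{(3E)-5-[(tert-butyldiphenylsilyl)oxy]-3-methylpent-3-en-1-yl}-1,5-dimethyl-6-oxabicyclo[3.2.1]octan-2-one F9. NaBH4 (MeOH, 0 °C) should deliver hydride axially, anti to the O6–C7 bridge, to give the equatorial C2 alcohol, and the route is rejoined at 19. This detour would also correct a wrong C2 configuration.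

Further compounds
F1 | step 8 | (3R,4R,5R,6S)-5-{(3E)-5-[(tert-butyldiphenylsilyl)oxy]-3-methylpent-3-en-1-yl}-4-{[(4-methoxybenzyl)oxy]methyl}-4,6-dimethylocta-1,7-diene-3,6-diol | C/C(=C\CO[Si](c1ccccc1)(c1ccccc1)C(C)(C)C)CC[C@@H]([C@@](C)(O)C=C)[C@](C)(COCc1ccc(OC)cc1)[C@H](O)C=C
F2 | step 8 | (1S,4R,5R,6R)-6-{(3E)-5-[(tert-butyldiphenylsilyl)oxy]-3-methylpent-3-en-1-yl}-5-{[(4-methoxybenzyl)oxy]methyl}-1,5-dimethylcyclohex-2-ene-1,4-diol | C/C(=C\CO[Si](c1ccccc1)(c1ccccc1)C(C)(C)C)CC[C@H]1[C@@](C)(O)C=C[C@@H](O)[C@@]1(C)COCc1ccc(OC)cc1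
F3 | step 5 | (4R,5S)-4-{(3E)-5-[(tert-butyldiphenylsilyl)oxy]-3-methylpent-3-en-1-yl}-5-methyloxolan-2-one | C/C(=C\CO[Si](c1ccccc1)(c1ccccc1)C(C)(C)C)CC[C@H]1[C@H](C)OC(=O)C1
F4 | step 5 | (3S,4R,5S)-4-{(3E)-5-[(tert-butyldiphenylsilyl)oxy]-3-methylpent-3-en-1-yl}-3-(hydroxymethyl)-5-methyloxolan-2-one | C/C(=C\CO[Si](c1ccccc1)(c1ccccc1)C(C)(C)C)CC[C@H]1[C@H](C)OC(=O)[C@@H]1CO
F5 | step 5 | (3R,4R,5S)-4-{(3E)-5-[(tert-butyldiphenylsilyl)oxy]-3-methylpent-3-en-1-yl}-3-(hydroxymethyl)-3,5-dimethyloxolan-2-one | C/C(=C\CO[Si](c1ccccc1)(c1ccccc1)C(C)(C)C)CC[C@H]1[C@H](C)OC(=O)[C@@]1(C)CO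
F6 | step 10 | (2R,3R,4S)-3-{(3E)-5-[(tert-butyldiphenylsilyl)oxy]-3-methylpent-3-en-1-yl}-4-hydroxy-2-{[(4-methoxybenzyl)oxy]methyl}-2,4-dimethylcyclohexan-1-one | C/C(=C\CO[Si](c1ccccc1)(c1ccccc1)C(C)(C)C)CC[C@H]1[C@@](C)(O)CCC(=O)[C@@]1(C)COCc1ccc(OC)cc1
F7 | step 10 | (2R,3R,4S)-3-{(3E)-5-[(tert-butyldiphenylsilyl)oxy]-3-methylpent-3-en-1-yl}-4-hydroxy-2-(hydroxymethyl)-2,4-dimethylcyclohexan-1-one | C/C(=C\CO[Si](c1ccccc1)(c1ccccc1)C(C)(C)C)CC[C@H]1[C@@](C)(O)CCC(=O)[C@@]1(C)CO
F8 | step 10 | primary 4-methylbenzenesulfonate of F7 | C/C(=C\CO[Si](c1ccccc1)(c1ccccc1)C(C)(C)C)CC[C@H]1[C@@](C)(O)CCC(=O)[C@@]1(C)COS(=O)(=O)c1ccc(C)cc1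
F9 | step 10 | (1R,5S,8R)-8-{(3E)-5-[(tert-butyldiphenylsilyl)oxy]-3-methylpent-3-en-1-yl}-1,5-dimethyl-6-oxabicyclo[3.2.1]octan-2-one | C/C(=C\CO[Si](c1ccccc1)(c1ccccc1)C(C)(C)C)CC[C@@H]1[C@]2(C)CO[C@@]1(C)CCC2=O
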